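**Retrosynthetic overview**
- Last operation: fluoride removal of a silyl ether on O8. Both esters, the C3 ketone and the free C4 tertiary alcohol are in place before any ring is formed.
- Rings, in the order of the biosynthesis and in one flask: first the ten-membered carbocycle by closing C6–C7 (C1–C10 of a farnesyl chain) through a silyl-cation-initiated cation–olefin cyclisation of an acyclic aldehyde/2-(silylmethyl)enoate (Me3Si+ leaves C13 where germacrene A loses H+), not an allyl-metal addition; then the γ-lactone by O6→C12 acyl transfer.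
- Acyclic precursor ⇐ C2–C3 ketone synthesis (alkyl-9-BBN + thioester) joining a C3–C6 west fragment to a C7–C10/C1–C2/C11–C13 east fragment.
- West ⇐ (S)-lactic acid (Seebach dioxolanone fixes C4; aldol with 2,2-dimethoxyacetaldehyde sets C5 and brings C6). East ⇐ D-glyceraldehyde acetonide (C8), catalytic anti-crotylboration (C9, C10), Wittig reaction with a silylmethyl ylide (C7=C11, C12, C13).

Assumption: the SMILES is taken as drawn, i.e. (4R,5R,6S,7R,8R,9R,10R) in germacrane numbering with the (R)-2-methylbutanoate on O5 and the isovalerate on O9; positions C1–C15 below use germacrane numbering.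

**Route**

Step 1
Reactants: 1 (S)-lactic acid; 2 pivalaldehyde
Product: 3 (2S,5S)-2-tert-butyl-5-methyl-1,3-dioxolan-4-one
Conditions: TsOH·H2O (cat.), H2SO4 (cat.), pentane, reflux, Dean–Stark; crystallisation at −78 °C
Reagents that add atoms: none
Why: Acid-catalysed acetalisation of the α-hydroxy acid (Seebach self-regeneration-of-stereocentres template) gives the cis-dioxolanone under thermodynamic control and crystallisation, so the new acetal centre is S and the lactate centre is untouched.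

Step 2
Reactants: 3 (2S,5S)-2-tert-butyl-5-methyl-1,3-dioxolan-4-one; 4 2,2-dimethoxyacetaldehyde
Product: 6 (2S,5R)-2-tert-butyl-5-[(1S)-1-hydroxy-2,2-dimethoxyethyl]-5-methyl-1,3-dioxolan-4-one, via lithium enolate 5 (not isolated)
Conditions: LiN(i-Pr)2 (LDA), THF, −78 °C; then anhydrous 4, −78 °C; aq. NH4Cl
Reagents that add atoms: none
Why: Aldol addition of the Seebach dioxolanone enolate, in which the aldehyde adds anti to the tert-butyl group (C4 is set with retention of the lactate configuration) through a chair Zimmerman–Traxler transition state with CH(OMe)2 equatorial, placing the new C5 hydroxyl anti to the ring oxygen (the 4,5 relationship of the target; the minor C5 epimer is removed by chromatography).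

Step 3
Reactants: 6 (2S,5R)-2-tert-butyl-5-[(1S)-1-hydroxy-2,2-dimethoxyethyl]-5-methyl-1,3-dioxolan-4-one; 7 (R)-2-methylbutanoic acid
Product: 8 (1S)-1-[(2S,4R)-2-tert-butyl-4-methyl-5-oxo-1,3-dioxolan-4-yl]-2,2-dimethoxyethyl (2R)-2-methylbutanoate
Conditions: DCC, DMAP (0.2 equiv), CH2Cl2, 0 °C → rt
Reagents that add atoms: none
Why: Steglich esterification of the only free hydroxyl puts the (R)-2-methylbutanoate on O5 before any other hydroxyl exists; no stereocentre is formed and the α-branched acid does not epimerise under these conditions.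

Step 4
Reactants: 8 (1S)-1-[(2S,4R)-2-tert-butyl-4-methyl-5-oxo-1,3-dioxolan-4-yl]-2,2-dimethoxyethyl (2R)-2-methylbutanoate
Product: 9 S-ethyl (2R,3S)-2-hydroxy-4,4-dimethoxy-2-methyl-3-{[(2R)-2-methylbutanoyl]oxy}butanethioate
Conditions: EtSH (5 equiv), NaSEt (10 mol %), THF, 0 °C → rt
Reagents that add atoms: ethanethiol, CCS
Why: Thiolate-catalysed acyl substitution at the activated acylal carbonyl (the usual nucleophilic opening of Seebach dioxolanones, here with a thiol) expels pivalaldehyde irreversibly and frees the C4 tertiary alcohol, while the ordinary 2-methylbutanoate does not transthioesterify; no stereocentre is touched.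

Step 5
Reactants: 10 methyl (triphenyl-λ5-phosphanylidene)acetate; 11 (iodomethyl)trimethylsilane
Product: 12 methyl 2-(triphenyl-λ5-phosphanylidene)-3-(trimethylsilyl)propanoate
Conditions: 10 (2.0 equiv), MeCN, reflux; phosphonium salt filtered off
Reagents that add atoms: none
Why: C-alkylation of the stabilised ylide by the α-silyl iodide followed by transylidation with the second equivalent of 10, the standard way to α-substituted stabilised Wittig reagents; no stereocentre.

Step 6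
Reactants: 13 (4R)-2,2-dimethyl-1,3-dioxolane-4-carbaldehyde (D-glyceraldehyde acetonide); 14 2-[(2E)-but-2-en-1-yl]-4,4,5,5-tetramethyl-1,3,2-dioxaborolane
Product: 15 (1R,2R)-1-[(4R)-2,2-dimethyl-1,3-dioxolan-4-yl]-2-methylbut-3-en-1-ol
Conditions: (R)-TRIP (5 mol %), 4 Å MS, toluene, −30 °C; aq. NaHCO3
Reagents that add atoms: none
Why: Chiral-phosphoric-acid-catalysed crotylboration through a closed chair transition state, in which the (E)-crotyl geometry gives the 9,10-anti relationship and the (R)-catalyst is expected to deliver the crotyl group to the Re face of the aldehyde against its Felkin bias to give the 8,9-syn adduct (the isomer also favoured by the (S,S)-tartrate crotylboronate with this aldehyde).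

Step 7
Reactants: 15 (1R,2R)-1-[(4R)-2,2-dimethyl-1,3-dioxolan-4-yl]-2-methylbut-3-en-1-ol; 16 3-methylbutanoyl chloride
Product: 17 (1R,2R)-1-[(4R)-2,2-dimethyl-1,3-dioxolan-4-yl]-2-methylbut-3-en-1-yl 3-methylbutanoate
Conditions: pyridine, DMAP (cat.), CH2Cl2, 0 °C → rt
Reagents that add atoms: none
Why: DMAP-catalysed acylation of the single free hydroxyl; O8 is still locked in the acetonide, so the isovalerate goes to O9 unambiguously.

Step 8
Reactants: 17 (1R,2R)-1-[(4R)-2,2-dimethyl-1,3-dioxolan-4-yl]-2-methylbut-3-en-1-yl 3-methylbutanoate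
Product: 18 (2R,3R,4R)-1,2-dihydroxy-4-methylhex-5-en-3-yl 3-methylbutanoate
Conditions: AcOH/H2O (4:1), 40 °C
Reagents that add atoms: none
Why: Acid hydrolysis of the terminal isopropylidene acetal; under these mildly acidic conditions O9→O8 acyl migration is slow.

Step 9
Reactants: 18 (2R,3R,4R)-1,2-dihydroxy-4-methylhex-5-en-3-yl 3-methylbutanoate; 12 methyl 2-(triphenyl-λ5-phosphanylidene)-3-(trimethylsilyl)propanoate
Product: 20 methyl (2Z,4R,5R,6R)-4-hydroxy-6-methyl-5-[(3-methylbutanoyl)oxy]-2-[(trimethylsilyl)methyl]octa-2,7-dienoate, via α-hydroxy aldehyde 19 (not isolated)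
Conditions: TEMPO (10 mol %), KBr (10 mol %), NaOCl (1.05 equiv), NaHCO3, CH2Cl2/H2O, 0 °C; organic phase dried, then 12 (1.5 equiv), CH2Cl2, rt → 40 °C
Reagents that add atoms: none
Why: Anelli (TEMPO/NaOCl) oxidation is selective for the primary alcohol of the 1,2-diol and the crude α-hydroxy aldehyde is trapped at once in a Wittig reaction with the stabilised ylide, which puts C8 trans to the ester (2Z by CIP because CH2Si outranks CO2Me), a geometry that cannot lactonise onto O8.

Step 10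
Reactants: 20 methyl (2Z,4R,5R,6R)-4-hydroxy-6-methyl-5-[(3-methylbutanoyl)oxy]-2-[(trimethylsilyl)methyl]octa-2,7-dienoate
Product: 21 methyl (2Z,4R,5R,6R)-4-[(tert-butyldimethylsilyl)oxy]-6-methyl-5-[(3-methylbutanoyl)oxy]-2-[(trimethylsilyl)methyl]octa-2,7-dienoate
Conditions: TBSOTf, 2,6-lutidine, CH2Cl2, −78 → 0 °C
Reagents that add atoms: tert-butyldimethylsilyl trifluoromethanesulfonate, CC(C)(C)[Si](C)(C)OS(=O)(=O)C(F)(F)F
Why: Silylation of the only free hydroxyl masks O8 so that later only O6 can close the lactone, and it suppresses vinylogous Peterson elimination of the 4-hydroxy allylsilane.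

Step 11
Reactants: 21 methyl (2Z,4R,5R,6R)-4-[(tert-butyldimethylsilyl)oxy]-6-methyl-5-[(3-methylbutanoyl)oxy]-2-[(trimethylsilyl)methyl]octa-2,7-dienoate; 9 S-ethyl (2R,3S)-2-hydroxy-4,4-dimethoxy-2-methyl-3-{[(2R)-2-methylbutanoyl]oxy}butanethioate
Product: 23 methyl (2Z,4R,5R,6R,10R,11S)-4-[(tert-butyldimethylsilyl)oxy]-10-hydroxy-12,12-dimethoxy-6,10-dimethyl-5-[(3-methylbutanoyl)oxy]-11-{[(2R)-2-methylbutanoyl]oxy}-9-oxo-2-[(trimethylsilyl)methyl]dodec-2-enoate, via alkylborane 22 (not isolated)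
Conditions: 9-BBN, THF, rt; then 9, Pd(PPh3)4 (5 mol %), Cu(O2C-C4H3S) (CuTC, 1.5 equiv), Cs2CO3 (1 equiv), THF, 45 °C
Reagents that add atoms: none
Why: Anti-Markovnikov hydroboration of the terminal vinyl group (the ester-deactivated trisubstituted alkene is inert) followed by a B-alkyl Liebeskind–Srogl ketone synthesis with the thioester forms the C2–C3 bond and the C3 ketone under conditions that tolerate the esters, the free tertiary alcohol and the allylsilane; no stereocentre is formed.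

Step 12
Reactants: 23 methyl (2Z,4R,5R,6R,10R,11S)-4-[(tert-butyldimethylsilyl)oxy]-10-hydroxy-12,12-dimethoxy-6,10-dimethyl-5-[(3-methylbutanoyl)oxy]-11-{[(2R)-2-methylbutanoyl]oxy}-9-oxo-2-[(trimethylsilyl)methyl]dodec-2-enoate
Product: 24 methyl (2Z,4R,5R,6R,10R,11S)-4-[(tert-butyldimethylsilyl)oxy]-10-hydroxy-6,10-dimethyl-5-[(3-methylbutanoyl)oxy]-11-{[(2R)-2-methylbutanoyl]oxy}-9,12-dioxo-2-[(trimethylsilyl)methyl]dodec-2-enoate
Conditions: Amberlyst-15, acetone/H2O (20:1), rt; used crude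
Reagents that add atoms: water, O
Why: Acid-resin hydrolysis of the dimethyl acetal unmasks the C6 aldehyde without cleaving the secondary TBS ether or protodesilylating the ester-deactivated allylsilane; the α-acyloxy aldehyde is carried on at once to avoid C5 epimerisation.

Step 13
Reactants: 24 methyl (2Z,4R,5R,6R,10R,11S)-4-[(tert-butyldimethylsilyl)oxy]-10-hydroxy-6,10-dimethyl-5-[(3-methylbutanoyl)oxy]-11-{[(2R)-2-methylbutanoyl]oxy}-9,12-dioxo-2-[(trimethylsilyl)methyl]dodec-2-enoate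
Product: 26 (4R,5R,6S,7S,8R,9R,10R)-8-[(tert-butyldimethylsilyl)oxy]-4-hydroxy-9-[(3-methylbutanoyl)oxy]-5-{[(2R)-2-methylbutanoyl]oxy}-3-oxogermacr-11(13)-en-12,6-olide, via 6-O-trimethylsilyl hydroxy ester 25 (not isolated)
Conditions: Me3SiNTf2 (0.3 equiv), CH2Cl2, 0.5 mM (slow addition of 24), −78 → −40 °C; then MeOH, TsOH·H2O (cat.), 0 °C → rt
Reagents that add atoms: none
Why: Proposed new method: a silyl-cation-initiated, silyl-terminated cation–olefin macrocyclisation (intramolecular Hosomi–Sakurai reaction) in which the O-silylated C6 oxocarbenium ion is attacked by the C7=C11 π bond and Me3Si+ is lost from C13, after which acid methanolysis of the 6-O-silyl ether lets O6 (O8 being silylated) close the lactone on the methyl ester; C6 (S) is expected from anti attack on the dioxolan-2-ylium ion formed by participation of the C5 ester (the 1,2-trans rule of C-glycosylation), C7 (R) from attack anti to the C8 silyloxy group with H8 eclipsing the alkene (A(1,3) strain with CH2SiMe3), and the C3 ketone is spared because it is less electrophilic and flanked by the quaternary C4; the closest known reactions are the Hosomi–Sakurai allylation of aldehydes and acetals with 2-(trimethylsilylmethyl)acrylates to give α-methylene-γ-butyrolactones and acyloxy-directed allylsilane additions, here run intramolecularly at high dilution to close a ten-membered ring.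

Step 14
Reactants: 26 (4R,5R,6S,7S,8R,9R,10R)-8-[(tert-butyldimethylsilyl)oxy]-4-hydroxy-9-[(3-methylbutanoyl)oxy]-5-{[(2R)-2-methylbutanoyl]oxy}-3-oxogermacr-11(13)-en-12,6-olide
Product: 27 (4R,5R,6S,7R,8R,9R,10R)-4,8-dihydroxy-9-[(3-methylbutanoyl)oxy]-5-{[(2R)-2-methylbutanoyl]oxy}-3-oxogermacr-11(13)-en-12,6-olide (CNP0269576.1)
Conditions: HF·pyridine, pyridine, THF, 0 °C → rt
Reagents that add atoms: none
Why: Buffered fluoride desilylation of the secondary TBS ether leaves the α-methylene lactone, both esters and the α-ketol untouched and changes no stereocentre.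

**Compound list**
1 | (S)-lactic acid | C[C@H](O)C(=O)O | starting material
2 | pivalaldehyde | CC(C)(C)C=O | starting material
3 | (2S,5S)-2-tert-butyl-5-methyl-1,3-dioxolan-4-one | CC(C)(C)[C@@H]1OC(=O)[C@H](C)O1 | intermediate
4 | 2,2-dimethoxyacetaldehyde | COC(OC)C=O | starting material
5 | lithium (2S)-2-tert-butyl-5-methyl-1,3-dioxol-4-olate (lithium enolate of 3) | CC(C)(C)[C@@H]1OC([O-])=C(C)O1.[Li+] | intermediate
6 | (2S,5R)-2-tert-butyl-5-[(1S)-1-hydroxy-2,2-dimethoxyethyl]-5-methyl-1,3-dioxolan-4-one | CC(C)(C)[C@@H]1OC(=O)[C@](C)(O1)[C@H](O)C(OC)OC | intermediate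
7 | (R)-2-methylbutanoic acid | CC[C@@H](C)C(=O)O | starting material
8 | (1S)-1-[(2S,4R)-2-tert-butyl-4-methyl-5-oxo-1,3-dioxolan-4-yl]-2,2-dimethoxyethyl (2R)-2-methylbutanoate | CC(C)(C)[C@@H]1OC(=O)[C@](C)(O1)[C@H](OC(=O)[C@H](C)CC)C(OC)OC | intermediate
9 | S-ethyl (2R,3S)-2-hydroxy-4,4-dimethoxy-2-methyl-3-{[(2R)-2-methylbutanoyl]oxy}butanethioate | CCSC(=O)[C@](C)(O)[C@H](OC(=O)[C@H](C)CC)C(OC)OC | intermediate
10 | methyl (triphenyl-λ5-phosphanylidene)acetate | COC(=O)C=P(c1ccccc1)(c1ccccc1)c1ccccc1 | starting material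
11 | (iodomethyl)trimethylsilane | C[Si](C)(C)CI | starting material
12 | methyl 2-(triphenyl-λ5-phosphanylidene)-3-(trimethylsilyl)propanoate | COC(=O)C(C[Si](C)(C)C)=P(c1ccccc1)(c1ccccc1)c1ccccc1 | intermediate
13 | (4R)-2,2-dimethyl-1,3-dioxolane-4-carbaldehyde | O=C[C@H]1COC(C)(C)O1 | starting material
14 | 2-[(2E)-but-2-en-1-yl]-4,4,5,5-tetramethyl-1,3,2-dioxaborolane | C/C=C/CB1OC(C)(C)C(C)(C)O1 | starting material
15 | (1R,2R)-1-[(4R)-2,2-dimethyl-1,3-dioxolan-4-yl]-2-methylbut-3-en-1-ol | C=C[C@@H](C)[C@@H](O)[C@H]1COC(C)(C)O1 | intermediate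
16 | 3-methylbutanoyl chloride | CC(C)CC(=O)Cl | starting material
17 | (1R,2R)-1-[(4R)-2,2-dimethyl-1,3-dioxolan-4-yl]-2-methylbut-3-en-1-yl 3-methylbutanoate | C=C[C@@H](C)[C@@H](OC(=O)CC(C)C)[C@H]1COC(C)(C)O1 | intermediate
18 | (2R,3R,4R)-1,2-dihydroxy-4-methylhex-5-en-3-yl 3-methylbutanoate | C=C[C@@H](C)[C@@H](OC(=O)CC(C)C)[C@H](O)CO | intermediate
19 | (2S,3R,4R)-2-hydroxy-4-methyl-1-oxohex-5-en-3-yl 3-methylbutanoate | C=C[C@@H](C)[C@@H](OC(=O)CC(C)C)[C@H](O)C=O | intermediate
20 | methyl (2Z,4R,5R,6R)-4-hydroxy-6-methyl-5-[(3-methylbutanoyl)oxy]-2-[(trimethylsilyl)methyl]octa-2,7-dienoate | C=C[C@@H](C)[C@@H](OC(=O)CC(C)C)[C@H](O)/C=C(\C[Si](C)(C)C)C(=O)OC | intermediate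
21 | methyl (2Z,4R,5R,6R)-4-[(tert-butyldimethylsilyl)oxy]-6-methyl-5-[(3-methylbutanoyl)oxy]-2-[(trimethylsilyl)methyl]octa-2,7-dienoate | C=C[C@@H](C)[C@@H](OC(=O)CC(C)C)[C@H](O[Si](C)(C)C(C)(C)C)/C=C(\C[Si](C)(C)C)C(=O)OC | intermediate
22 | methyl (2Z,4R,5R,6R)-8-(9-borabicyclo[3.3.1]nonan-9-yl)-4-[(tert-butyldimethylsilyl)oxy]-6-methyl-5-[(3-methylbutanoyl)oxy]-2-[(trimethylsilyl)methyl]oct-2-enoate | C(C[C@@H](C)[C@@H](OC(=O)CC(C)C)[C@H](O[Si](C)(C)C(C)(C)C)/C=C(\C[Si](C)(C)C)C(=O)OC)B1C2CCCC1CCC2 | intermediate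
23 | methyl (2Z,4R,5R,6R,10R,11S)-4-[(tert-butyldimethylsilyl)oxy]-10-hydroxy-12,12-dimethoxy-6,10-dimethyl-5-[(3-methylbutanoyl)oxy]-11-{[(2R)-2-methylbutanoyl]oxy}-9-oxo-2-[(trimethylsilyl)methyl]dodec-2-enoate | C[Si](C)(C)C/C(C(=O)OC)=C\[C@@H](O[Si](C)(C)C(C)(C)C)[C@H](OC(=O)CC(C)C)[C@H](C)CCC(=O)[C@](C)(O)[C@@H](C(OC)OC)OC(=O)[C@H](C)CC | intermediate
24 | methyl (2Z,4R,5R,6R,10R,11S)-4-[(tert-butyldimethylsilyl)oxy]-10-hydroxy-6,10-dimethyl-5-[(3-methylbutanoyl)oxy]-11-{[(2R)-2-methylbutanoyl]oxy}-9,12-dioxo-2-[(trimethylsilyl)methyl]dodec-2-enoate | C[Si](C)(C)C/C(C(=O)OC)=C\[C@@H](O[Si](C)(C)C(C)(C)C)[C@H](OC(=O)CC(C)C)[C@H](C)CCC(=O)[C@](C)(O)[C@@H](C=O)OC(=O)[C@H](C)CC | intermediate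
25 | methyl (4R,5R,6S,7R,8R,9R,10R)-8-[(tert-butyldimethylsilyl)oxy]-4-hydroxy-9-[(3-methylbutanoyl)oxy]-5-{[(2R)-2-methylbutanoyl]oxy}-3-oxo-6-[(trimethylsilyl)oxy]germacr-11(13)-en-12-oate | C=C(C(=O)OC)[C@@H]1[C@@H](O[Si](C)(C)C(C)(C)C)[C@H](OC(=O)CC(C)C)[C@H](C)CCC(=O)[C@](C)(O)[C@H](OC(=O)[C@H](C)CC)[C@H]1O[Si](C)(C)C | intermediate
26 | (4R,5R,6S,7S,8R,9R,10R)-8-[(tert-butyldimethylsilyl)oxy]-4-hydroxy-9-[(3-methylbutanoyl)oxy]-5-{[(2R)-2-methylbutanoyl]oxy}-3-oxogermacr-11(13)-en-12,6-olide | C=C1C(=O)O[C@H]2[C@H]1[C@@H](O[Si](C)(C)C(C)(C)C)[C@H](OC(=O)CC(C)C)[C@H](C)CCC(=O)[C@](C)(O)[C@@H]2OC(=O)[C@H](C)CC | intermediate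
27 | (4R,5R,6S,7R,8R,9R,10R)-4,8-dihydroxy-9-[(3-methylbutanoyl)oxy]-5-{[(2R)-2-methylbutanoyl]oxy}-3-oxogermacr-11(13)-en-12,6-olide (CNP0269576.1) | C=C1C(=O)O[C@H]2[C@H]1[C@@H](O)[C@H](OC(=O)CC(C)C)[C@H](C)CCC(=O)[C@](C)(O)[C@@H]2OC(=O)[C@H](C)CC | target

**Step count**
Total: 14 steps. Longest linear sequence: 9 steps (13 → 27, steps 6–14); the west branch (1 → 27) is 8 steps.

**Steps most likely to fail, each with a fallback**

Step 13 (macrocyclisation/lactonisation). The ester-substituted allylsilane is a weak π-nucleophile, the ten-membered closure has no entropic help, the γ-keto aldehyde can hemiketalise, and the C6 configuration depends on ester participation winning over Felkin control. The fallback sets out from 24 and comes back at 26. Bromodesilylation of 24 with NBS (CH2Cl2, −78 °C) moves the double bond to C11=C13 and puts bromine on C7, giving the C7-bromo 11(13)-ene isomer of 24 F1. CrCl2 in THF at high dilution then closes C6–C7 by a Nozaki–Hiyama allylation through the allylchromium species, which adds to the aldehyde only, to give (as its chromium alkoxide) the 6-hydroxy methyl ester F2. Treatment with TsOH lactonises F2 to 26.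

Step 11 (fragment union). The thioester is α-quaternary, so transmetalation may be slow and the acyl palladium intermediate may decarbonylate; carbonate at 45 °C may also move the O5 ester. The fallback sets out from 21 and comes back at 23. Hydroboration of 21 with 9-BBN followed by I2/NaOMe gives the primary iodide methyl (2Z,4R,5R,6R)-4-[(tert-butyldimethylsilyl)oxy]-8-iodo-6-methyl-5-[(3-methylbutanoyl)oxy]-2-[(trimethylsilyl)methyl]oct-2-enoate F3. Zinc insertion (Zn dust, LiCl, THF) gives the corresponding alkylzinc iodide F4, which is coupled with thioester 9 under neutral Fukuyama conditions (PdCl2(PPh3)2, toluene, rt) to give 23.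

Step 9 (diol oxidation/Wittig). The primary-selective oxidation of a free 1,2-diol can over-oxidise or cleave, the α-hydroxy aldehyde can dimerise or suffer acyl migration, and the hindered ylide may react slowly. The fallback sets out from 18 and comes back at 21, so step 10 is no longer needed. Bis-silylation of 18 (TBSOTf, 2,6-lutidine) gives (2R,3R,4R)-1,2-bis[(tert-butyldimethylsilyl)oxy]-4-methylhex-5-en-3-yl 3-methylbutanoate F5. Selective cleavage of the primary silyl ether (HF·pyridine, pyridine, THF, 0 °C) gives (2R,3R,4R)-2-[(tert-butyldimethylsilyl)oxy]-1-hydroxy-4-methylhex-5-en-3-yl 3-methylbutanoate F6. Dess–Martin oxidation gives the configurationally more robust aldehyde (2S,3R,4R)-2-[(tert-butyldimethylsilyl)oxy]-4-methyl-1-oxohex-5-en-3-yl 3-methylbutanoate F7, and Wittig reaction of F7 with 12 gives 21.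

**Further compounds**
F1 | step 13 | methyl 3-bromo-2-methylidene analogue of 24 (bromine on C7 and C11=C13 in place of C7=C11 and CH2SiMe3; both C7 epimers; all other centres as in 24) | C=C(C(=O)OC)C(Br)[C@@H](O[Si](C)(C)C(C)(C)C)[C@H](OC(=O)CC(C)C)[C@H](C)CCC(=O)[C@](C)(O)[C@@H](C=O)OC(=O)[C@H](C)CC
F2 | step 13 | methyl (4R,5R,6S,7S,8R,9R,10R)-8-[(tert-butyldimethylsilyl)oxy]-4,6-dihydroxy-9-[(3-methylbutanoyl)oxy]-5-{[(2R)-2-methylbutanoyl]oxy}-3-oxogermacr-11(13)-en-12-oate | C=C(C(=O)OC)[C@@H]1[C@@H](O[Si](C)(C)C(C)(C)C)[C@H](OC(=O)CC(C)C)[C@H](C)CCC(=O)[C@](C)(O)[C@H](OC(=O)[C@H](C)CC)[C@H]1O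
F3 | step 11 | methyl (2Z,4R,5R,6R)-4-[(tert-butyldimethylsilyl)oxy]-8-iodo-6-methyl-5-[(3-methylbutanoyl)oxy]-2-[(trimethylsilyl)methyl]oct-2-enoate | ICC[C@@H](C)[C@@H](OC(=O)CC(C)C)[C@H](O[Si](C)(C)C(C)(C)C)/C=C(\C[Si](C)(C)C)C(=O)OC
F4 | step 11 | alkylzinc iodide from F3 (C–ZnI in place of C–I) | I[Zn]CC[C@@H](C)[C@@H](OC(=O)CC(C)C)[C@H](O[Si](C)(C)C(C)(C)C)/C=C(\C[Si](C)(C)C)C(=O)OC
F5 | step 9 | (2R,3R,4R)-1,2-bis[(tert-butyldimethylsilyl)oxy]-4-methylhex-5-en-3-yl 3-methylbutanoate | C=C[C@@H](C)[C@@H](OC(=O)CC(C)C)[C@H](O[Si](C)(C)C(C)(C)C)CO[Si](C)(C)C(C)(C)C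
F6 | step 9 | (2R,3R,4R)-2-[(tert-butyldimethylsilyl)oxy]-1-hydroxy-4-methylhex-5-en-3-yl 3-methylbutanoate | C=C[C@@H](C)[C@@H](OC(=O)CC(C)C)[C@H](O[Si](C)(C)C(C)(C)C)CO
F7 | step 9 | (2S,3R,4R)-2-[(tert-butyldimethylsilyl)oxy]-4-methyl-1-oxohex-5-en-3-yl 3-methylbutanoate | C=C[C@@H](C)[C@@H](OC(=O)CC(C)C)[C@H](O[Si](C)(C)C(C)(C)C)C=O
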